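Eudesmane numbering is used for the decalin (ring A = C1–C5 and C10, ring B = C5–C10; C14 and C15 are the methyl groups on C10 and C4, C11 is the carbinol carbon). The last bonds are disconnected first: the C11 carbinol to a methyl ester (MeMgBr), and the C4–O aryl ether to the C4=C15 olefin plus magnolol (acid-catalysed Markovnikov capture of the eudesm-4-yl cation from the α face).
The exocyclic olefin comes from a C4 ketone (Wittig) and the ketone from a C4=C5 olefin (hydroboration, oxidation). C5 (α to the ketone) and C7 (α to the ester) are set by equilibration to the trans-fused decalin with an equatorial ester.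
Key disconnection: ring A is cut at C1–C2 and C4–C5. This leaves the three-carbon bis-ylide Ph3P=CH–CH2–CH=PPh3 (C2–C3–C4) and a ring-B keto aldehyde, and one twofold Wittig operation makes both bonds as C1=C2 and C4=C5.
Feature that allows it: C1 and C5 are both bonded to the quaternary C10 of ring B. At the carbonyl oxidation level (aldehyde C1, ring ketone C5) they form a 2-formyl-2-methylcyclohexanone, a 1,3-dicarbonyl that cannot enolise between its carbonyl groups and has exactly the spacing of a 1,3-bis-ylide.
Order of ring formation: ring B is present in the purchased methyl (1R)-3-oxocyclohexane-1-carboxylate (C10 is made quaternary by formylation and methylation), ring A is closed in the key step, and the two aryl rings arrive together as magnolol.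

Key step: step 3

Remark: methyl (1R)-3-oxocyclohexane-1-carboxylate is taken as a purchasable single enantiomer (one esterification from the commercial (R)-acid); C7 epimers that may arise in base are expected to converge in step 6.

Step 1
Reactants: 1 methyl (1R)-3-oxocyclohexane-1-carboxylate
Product: 2 methyl (1R,4Z)-4-(hydroxymethylidene)-3-oxocyclohexane-1-carboxylate
Conditions: NaH, HCO2Et, EtOH (cat.), Et2O, 0 °C to rt; then cold aq. HCl
Reagents that add atoms: ethyl formate, CCOC=O
Why: Crossed Claisen condensation (α-formylation of a ketone) should take place at the less hindered α-methylene C10, remote from the ester-bearing C7, the product being drained from the equilibrium as its stabilised sodium enolate so that the weakly acidic C7–H is hardly exposed to base, and no new stereocentre is formed.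

Step 2
Reactants: 2 methyl (1R,4Z)-4-(hydroxymethylidene)-3-oxocyclohexane-1-carboxylate
Product: 3 methyl (1R,4S)-4-formyl-4-methyl-3-oxocyclohexane-1-carboxylate
Conditions: MeI, K2CO3, acetone, 40 °C
Reagents that add atoms: iodomethane, CI
Why: C-Alkylation of the enolate of the β-keto aldehyde creates the quaternary C10, iodomethane being expected to enter axially on the half-chair that keeps the C7 ester equatorial so that the new methyl group is cis to the ester (the sense known for alkylations of 5-substituted 2-alkylcyclohexanone enolates), while the minor C10 epimer and any O-methyl enol ether are removed by chromatography at this stage.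

Step 3
Reactants: 3 methyl (1R,4S)-4-formyl-4-methyl-3-oxocyclohexane-1-carboxylate; 4 propane-1,3-diylbis(triphenylphosphonium) dibromide
Product: 7 methyl (2R,4aS)-4a-methyl-1,2,3,4,4a,7-hexahydronaphthalene-2-carboxylate, via bis-ylide 5 (not isolated), via Z-alkenyl ylide 6 (not isolated)
Conditions: 4, KN(SiMe3)2 (2 equiv), THF, −78 to 0 °C; then 3 added slowly at high dilution, −78 to 65 °C
Reagents that add atoms: none
Why: The bis-ylide 5, formed from 4 under salt-free conditions, first olefinates the more electrophilic, non-enolisable aldehyde carbon C1 of 3 through its terminus C2 to give the Z-alkenyl ylide 6, and the remaining ylide carbon C4 then adds to the ring-B ketone carbon C5 and collapses through a second oxaphosphetane, so that C1=C2 and C4=C5 are made in one flask and ring A is closed. The closest known reaction type is the twofold Wittig cyclisation of propane-1,3-diylidene bis-ylides with dialdehydes, combined with the intramolecular Wittig olefination of ketones. Ring A closes by 6-exo-trig attack of the C4 ylide on the C5 carbonyl, which is possible only from the Z isomer of the C1=C2 double bond that non-stabilised ylides deliver. No new stereocentre is formed: the quaternary C10, flanked by both carbonyl groups, cannot enolise and keeps its configuration, while C7 (α to the ester) may epimerise and is corrected in step 6. The step needs the aldehyde to react before the ketone and the ketone before the ester, which the graded electrophilicity of the three carbonyl groups, the slow addition of 3 at high dilution and the entropic advantage of the ring closure should secure.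

Step 4
Reactants: 7 methyl (2R,4aS)-4a-methyl-1,2,3,4,4a,7-hexahydronaphthalene-2-carboxylate
Product: 8 methyl (2R,4aR)-4a-methyl-1,2,3,4,4a,5,6,7-octahydronaphthalene-2-carboxylate
Conditions: H2 (1 atm), RhCl(PPh3)3 (cat.), toluene–EtOH, rt
Reagents that add atoms: none
Why: Homogeneous hydrogenation with RhCl(PPh3)3 should saturate the cis-disubstituted C1=C2 olefin and leave the hindered trisubstituted C4=C5 olefin and the ester untouched, and no stereocentre is formed.

Step 5
Reactants: 8 methyl (2R,4aR)-4a-methyl-1,2,3,4,4a,5,6,7-octahydronaphthalene-2-carboxylate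
Product: 10 methyl (2R,4aR,8R,8aR)-8-hydroxy-4a-methyldecahydronaphthalene-2-carboxylate, via alkylborane 9 (not isolated)
Conditions: BH3·THF, THF, 0 °C to rt; then H2O2, aq. NaOH, 0 °C
Reagents that add atoms: hydrogen peroxide, OO
Why: Hydroboration–oxidation should place boron on the less substituted C4 and deliver hydrogen to C5 on the same α face, anti to the angular C10 methyl group, which sets the trans ring fusion (H5 α) and the α C4 alcohol, the olefin reacting much faster with borane than the ester.

Step 6
Reactants: 10 methyl (2R,4aR,8R,8aR)-8-hydroxy-4a-methyldecahydronaphthalene-2-carboxylate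
Product: 11 methyl (2R,4aR,8aR)-4a-methyl-8-oxodecahydronaphthalene-2-carboxylate
Conditions: Dess–Martin periodinane, CH2Cl2, rt; then NaOMe (cat.), MeOH, 50 °C
Reagents that add atoms: none
Why: Dess–Martin oxidation gives the C4 ketone, and the base equilibration that follows exploits the fact that C5 (α to the ketone) and C7 (α to the ester) are both epimerisable to funnel the material into the trans-fused decalin with an equatorial ester, so that only C10 had to be fixed earlier.

Step 7
Reactants: 11 methyl (2R,4aR,8aR)-4a-methyl-8-oxodecahydronaphthalene-2-carboxylate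
Product: 12 methyl (2R,4aR,8aS)-4a-methyl-8-methylidenedecahydronaphthalene-2-carboxylate
Conditions: Ph3PCH3Br, KOtBu, toluene, 0 to 60 °C
Reagents that add atoms: methyltriphenylphosphonium bromide, C[P+](c1ccccc1)(c1ccccc1)c1ccccc1.[Br-]
Why: Wittig methylenation installs C15 as the exocyclic methylene because the ketone is far more electrophilic toward the ylide than the ester, and epimerisation at C5 or C7 under the basic conditions can only return the thermodynamic trans-fused, equatorial isomer.

Step 8
Reactants: 12 methyl (2R,4aR,8aS)-4a-methyl-8-methylidenedecahydronaphthalene-2-carboxylate; 13 magnolol (5,5'-di(prop-2-en-1-yl)-[1,1'-biphenyl]-2,2'-diol)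
Product: 14 methyl (2R,4aR,8R,8aR)-8-{[2'-hydroxy-5,5'-di(prop-2-en-1-yl)-[1,1'-biphenyl]-2-yl]oxy}-4a,8-dimethyldecahydronaphthalene-2-carboxylate
Conditions: 13 (excess), TfOH (5 mol %), CH2Cl2, −78 to −30 °C; then Et3N
Reagents that add atoms: none
Why: Brønsted acid-catalysed Markovnikov hydroaryloxylation of the 1,1-disubstituted olefin: protonation at C15 gives the tertiary eudesm-4-yl cation, which a phenol oxygen of 13 should capture from the equatorial α face because the axial β face is blocked by the 1,3-diaxial C10 methyl group, so that C4 is set with oxygen α and methyl β, while low temperature keeps kinetic O-alkylation ahead of ring C-alkylation and leaves the allyl groups, which could only give secondary cations, untouched, and the excess of the symmetric diol suppresses twofold etherification.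

Step 9
Reactants: 14 methyl (2R,4aR,8R,8aR)-8-{[2'-hydroxy-5,5'-di(prop-2-en-1-yl)-[1,1'-biphenyl]-2-yl]oxy}-4a,8-dimethyldecahydronaphthalene-2-carboxylate
Product: 16 eudesmagnolol (5,5'-di(prop-2-en-1-yl)-2'-{[(1R,4aR,7R,8aR)-7-(2-hydroxypropan-2-yl)-1,4a-dimethyldecahydronaphthalen-1-yl]oxy}-[1,1'-biphenyl]-2-ol), via methyl ketone 15 (not isolated)
Conditions: MeMgBr (excess), THF, 0 °C to rt; then H2O
Reagents that add atoms: methylmagnesium bromide, C[Mg]Br
Why: Twofold Grignard addition to the methyl ester, after the first equivalent has deprotonated the phenol, gives the C11 tertiary carbinol by way of the methyl ketone 15, while the tertiary aryl ether, the allyl groups and all stereocentres are untouched.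

Compound list
1 | methyl (1R)-3-oxocyclohexane-1-carboxylate | COC(=O)[C@@H]1CCCC(=O)C1 | starting material
2 | methyl (1R,4Z)-4-(hydroxymethylidene)-3-oxocyclohexane-1-carboxylate | COC(=O)[C@@H]1CC/C(=C/O)C(=O)C1 | intermediate
3 | methyl (1R,4S)-4-formyl-4-methyl-3-oxocyclohexane-1-carboxylate (methyl and ester cis) | COC(=O)[C@@H]1CC[C@@](C)(C=O)C(=O)C1 | intermediate
4 | propane-1,3-diylbis(triphenylphosphonium) dibromide | [Br-].[Br-].C(C[P+](c1ccccc1)(c1ccccc1)c1ccccc1)C[P+](c1ccccc1)(c1ccccc1)c1ccccc1 | starting material
5 | bis-ylide: (propane-1,3-diylidene)bis(triphenyl-λ5-phosphane) | C(C=P(c1ccccc1)(c1ccccc1)c1ccccc1)C=P(c1ccccc1)(c1ccccc1)c1ccccc1 | intermediate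
6 | Z-alkenyl ylide: methyl (1R,4S)-4-methyl-3-oxo-4-[(1Z)-4-(triphenyl-λ5-phosphanylidene)but-1-en-1-yl]cyclohexane-1-carboxylate | COC(=O)[C@@H]1CC[C@@](C)(/C=C\CC=P(c2ccccc2)(c2ccccc2)c2ccccc2)C(=O)C1 | intermediate
7 | methyl (2R,4aS)-4a-methyl-1,2,3,4,4a,7-hexahydronaphthalene-2-carboxylate | COC(=O)[C@@H]1CC[C@@]2(C)C=CCC=C2C1 | intermediate
8 | methyl (2R,4aR)-4a-methyl-1,2,3,4,4a,5,6,7-octahydronaphthalene-2-carboxylate | COC(=O)[C@@H]1CC[C@@]2(C)CCCC=C2C1 | intermediate
9 | C4 alkylborane: methyl (2R,4aR,8R,8aS)-8-boranyl-4a-methyldecahydronaphthalene-2-carboxylate (boron on C4 and the new hydrogen on C5 both α; monoalkylborane shown) | COC(=O)[C@@H]1CC[C@@]2(C)CCC[C@@H](B)[C@@H]2C1 | intermediate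
10 | methyl (2R,4aR,8R,8aR)-8-hydroxy-4a-methyldecahydronaphthalene-2-carboxylate | COC(=O)[C@@H]1CC[C@@]2(C)CCC[C@@H](O)[C@@H]2C1 | intermediate
11 | methyl (2R,4aR,8aR)-4a-methyl-8-oxodecahydronaphthalene-2-carboxylate (trans-fused, ester equatorial) | COC(=O)[C@@H]1CC[C@@]2(C)CCCC(=O)[C@@H]2C1 | intermediate
12 | methyl (2R,4aR,8aS)-4a-methyl-8-methylidenedecahydronaphthalene-2-carboxylate | COC(=O)[C@@H]1CC[C@@]2(C)CCCC(=C)[C@@H]2C1 | intermediate
13 | magnolol, 5,5'-di(prop-2-en-1-yl)-[1,1'-biphenyl]-2,2'-diol | C=CCc1ccc(O)c(-c2cc(CC=C)ccc2O)c1 | starting material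
14 | methyl (2R,4aR,8R,8aR)-8-{[2'-hydroxy-5,5'-di(prop-2-en-1-yl)-[1,1'-biphenyl]-2-yl]oxy}-4a,8-dimethyldecahydronaphthalene-2-carboxylate | COC(=O)[C@@H]1CC[C@@]2(C)CCC[C@@](C)(Oc3ccc(CC=C)cc3-c3cc(CC=C)ccc3O)[C@@H]2C1 | intermediate
15 | methyl ketone: 1-[(2R,4aR,8R,8aR)-8-{[2'-hydroxy-5,5'-di(prop-2-en-1-yl)-[1,1'-biphenyl]-2-yl]oxy}-4a,8-dimethyldecahydronaphthalen-2-yl]ethan-1-one | CC(=O)[C@@H]1CC[C@@]2(C)CCC[C@@](C)(Oc3ccc(CC=C)cc3-c3cc(CC=C)ccc3O)[C@@H]2C1 | intermediate
16 | eudesmagnolol, 5,5'-di(prop-2-en-1-yl)-2'-{[(1R,4aR,7R,8aR)-7-(2-hydroxypropan-2-yl)-1,4a-dimethyldecahydronaphthalen-1-yl]oxy}-[1,1'-biphenyl]-2-ol | C=CCc1ccc(O)c(-c2cc(CC=C)ccc2O[C@]2(C)CCC[C@]3(C)CC[C@@H](C(C)(C)O)C[C@H]32)c1 | target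

Total step count: 9. Longest linear sequence: 9 steps (1 to 16).

Steps most likely to fail

Step 8. The process at risk is the capture of the tertiary cation by the hindered phenol oxygen: the ether may ionise back, the cation may lose a proton to ring olefins, or it may alkylate the arene ring before O-capture is secured. The fallback sets out from 12 and replaces the acid by a cobalt-catalysed MHAT radical–polar crossover Markovnikov hydroetherification ([N,N'-bis(3,5-di-tert-butylsalicylidene)-1,2-cyclohexanediaminato]cobalt, N-fluoro-2,4,6-trimethylpyridinium tetrafluoroborate, 1,1,3,3-tetramethyldisiloxane, PhCF3, rt). The phenol partner is 5,5'-dibromo-[1,1'-biphenyl]-2,2'-diol, used in place of 13 because aryl bromides, unlike allyl groups, are inert to the cobalt hydride. This should give the dibromo ether methyl (2R,4aR,8R,8aR)-8-[(5,5'-dibromo-2'-hydroxy-[1,1'-biphenyl]-2-yl)oxy]-4a,8-dimethyldecahydronaphthalene-2-carboxylate F1. Twofold Stille allylation of F1 (allyltributylstannane, Pd(PPh3)4, DMF, 90 °C) comes back to the route at 14.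

Step 3. The process at risk is the second, intramolecular olefination at the hindered ketone: the ylide may instead enolise the ketone, or the mono-olefinated ylide may oligomerise. The fallback sets out from 3: twofold Wittig methylenation (Ph3PCH3Br, KOtBu) should give the diene methyl (1R,4S)-4-ethenyl-4-methyl-3-methylidenecyclohexane-1-carboxylate F2. Its vinyl carbon (C1) and exocyclic methylene carbon (C5) are then stitched to penta-1,4-diene by cross-metathesis followed by ring-closing metathesis (second-generation Hoveyda–Grubbs catalyst, CH2Cl2, 40 °C, loss of ethene). This again forms C1=C2 and C4=C5 in one operation and comes back to the route at 7.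

Step 5. The process at risk is slow or face-unselective hydroboration of the hindered trisubstituted olefin next to the quaternary centre, with competing reduction of the ester. The fallback sets out from 8: epoxidation with mCPBA from the α face should give the oxirane methyl (2R,4aR,8R,8aS)-8,8a-epoxy-4a-methyldecahydronaphthalene-2-carboxylate F3. Its BF3·OEt2-promoted Meinwald rearrangement (opening to the tertiary C5 cation, 1,2-hydride shift from C4), followed by the NaOMe equilibration of step 6, comes back to the route at 11.

Further compounds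
F1 | step 8 | methyl (2R,4aR,8R,8aR)-8-[(5,5'-dibromo-2'-hydroxy-[1,1'-biphenyl]-2-yl)oxy]-4a,8-dimethyldecahydronaphthalene-2-carboxylate | COC(=O)[C@@H]1CC[C@@]2(C)CCC[C@@](C)(Oc3ccc(Br)cc3-c3cc(Br)ccc3O)[C@@H]2C1
F2 | step 3 | methyl (1R,4S)-4-ethenyl-4-methyl-3-methylidenecyclohexane-1-carboxylate | COC(=O)[C@@H]1CC[C@@](C)(C=C)C(=C)C1
F3 | step 5 | methyl (2R,4aR,8R,8aS)-8,8a-epoxy-4a-methyldecahydronaphthalene-2-carboxylate (oxirane oxygen α, anti to the angular methyl) | COC(=O)[C@@H]1CC[C@@]2(C)CCC[C@H]3O[C@]32C1
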